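**Retrosynthetic overview**
1. Target 22 ⇐ phenol desilylation, C6 allylic hydroxylation, C3 oxidation and C19 acylation of diol 15, which already holds rings A and B and C4, C8 and C9.
2. Diol 15 ⇐ one cationic cascade from the acyclic (3S,4R)-epoxy alcohol 12: epoxide opening closes ring A, then ring B (chair–chair) to the labd-13-en-8-yl cation, which rearranges as in the proposed biogenesis (H-9→C8, CH3-20 C10→C9, loss of H-5) to the halim-5(10)-ene.
3. Epoxy alcohol 12 ⇐ Sharpless epoxidation of (Z)-allylic alcohol 11 ⇐ B-alkyl Suzuki coupling of triene 6 with (Z)-iodide 9.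
4. Triene 6 ⇐ (E)-geranylacetone 1: butenolide by enolate hydroxylation and Bestmann annulation, then terminal SeO2 oxidation and methylenation.
5. Ring order: butenolide → oxirane → ring A → ring B (the last two in one flask).

Assumption: from compound 2 onwards all carbons carry the locants of the final halimane skeleton (C19 = oxygenated carbon on C4, C20 = methyl on C9, C15 = lactone carbonyl), and 1 is bought as the pure (E)-isomer.

**Route**

Step 1
Reactants: 1 (E)-geranylacetone
Product: 2 (5E)-1-hydroxy-6,10-dimethylundeca-5,9-dien-2-one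
Conditions: KN(SiMe3)2, THF, −78 °C; then 3-phenyl-2-(phenylsulfonyl)oxaziridine, −78 °C; aq NH4Cl
Reagents that add atoms: 3-phenyl-2-(phenylsulfonyl)oxaziridine, O=S(=O)(c1ccccc1)N1OC1c1ccccc1
Why: The bulky amide base gives the kinetic methyl-side potassium enolate, which attacks the electrophilic oxygen of the N-sulfonyloxaziridine (Davis enolate hydroxylation) without touching the isolated olefins; no stereocentre is formed.

Step 2
Reactants: 2 (5E)-1-hydroxy-6,10-dimethylundeca-5,9-dien-2-one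
Product: 3 4-[(3E)-4,8-dimethylnona-3,7-dien-1-yl]furan-2(5H)-one
Conditions: Ph3P=C=C=O, toluene, 110 °C
Reagents that add atoms: (triphenylphosphoranylidene)ketene, O=C=C=P(c1ccccc1)(c1ccccc1)c1ccccc1
Why: Bestmann butenolide synthesis: the hydroxyl adds to the ketene ylide and the resulting ester-stabilised ylide closes on the neighbouring ketone by intramolecular Wittig reaction, forming the butenolide ring (C13–C16).

Step 3
Reactants: 3 4-[(3E)-4,8-dimethylnona-3,7-dien-1-yl]furan-2(5H)-one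
Product: 5 (2E,6E)-2,6-dimethyl-9-(5-oxo-2,5-dihydrofuran-3-yl)nona-2,6-dienal, via allylic alcohol 4 (not isolated)
Conditions: SeO2 (0.3 equiv), t-BuOOH, CH2Cl2, 0 °C → rt; then MnO2, rt
Reagents that add atoms: selenium dioxide, O=[Se]=O; tert-butyl hydroperoxide, CC(C)(C)OO
Why: Riley oxidation (ene reaction, then [2,3]-shift) takes the (E)-methyl of the terminal, most accessible gem-dimethyl olefin while the electron-poor butenolide olefin is inert, and MnO2 converges the allylic alcohol to the (E)-enal.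

Step 4
Reactants: 5 (2E,6E)-2,6-dimethyl-9-(5-oxo-2,5-dihydrofuran-3-yl)nona-2,6-dienal
Product: 6 4-[(3E,7E)-4,8-dimethyldeca-3,7,9-trien-1-yl]furan-2(5H)-one
Conditions: Ph3PCH3Br, KN(SiMe3)2, THF, 0 °C; ylide (1.05 equiv) added to 5 at −78 °C, then to 0 °C
Reagents that add atoms: methyltriphenylphosphonium bromide, C[P+](c1ccccc1)(c1ccccc1)c1ccccc1.[Br-]
Why: Wittig methylenation of the aldehyde is far faster at −78 °C than any reaction of the ylide with the lactone, and the existing (E)-olefin geometry is untouched.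

Step 5
Reactants: 7 prop-2-yn-1-ol
Product: 9 (2Z)-3-iodo-2-methylprop-2-en-1-ol, via alkenylmagnesium alkoxide 8 (not isolated)
Conditions: MeMgBr (2.5 equiv), CuI (10 mol%), THF, −10 °C → rt; then I2, −10 °C; aq NH4Cl
Reagents that add atoms: methylmagnesium bromide, C[Mg]Br; iodine, II
Why: Copper-catalysed anti-carbomagnesiation of the propargylic alkoxide puts methyl on C2 and the alkoxide-chelated magnesium on C3, and iodinolysis with retention gives only the (Z)-iodide.

Step 6
Reactants: 6 4-[(3E,7E)-4,8-dimethyldeca-3,7,9-trien-1-yl]furan-2(5H)-one; 9 (2Z)-3-iodo-2-methylprop-2-en-1-ol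
Product: 11 4-[(3E,7E,11Z)-13-hydroxy-4,8,12-trimethyltrideca-3,7,11-trien-1-yl]furan-2(5H)-one, via alkylborane 10 (not isolated)
Conditions: 9-BBN, THF, 0 °C → rt; then 9, PdCl2(dppf) (5 mol%), AsPh3, Cs2CO3, DMF/H2O, rt
Reagents that add atoms: none
Why: 9-BBN adds anti-Markovnikov to the terminal CH2 of the diene only (the butenolide is inert), and B-alkyl Suzuki–Miyaura coupling with the alkenyl iodide proceeds with retention, so the chain ends cis to CH2OH (11Z).

Step 7
Reactants: 11 4-[(3E,7E,11Z)-13-hydroxy-4,8,12-trimethyltrideca-3,7,11-trien-1-yl]furan-2(5H)-one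
Product: 12 4-{(3E,7E)-10-[(2S,3R)-3-(hydroxymethyl)-3-methyloxiran-2-yl]-4,8-dimethyldeca-3,7-dien-1-yl}furan-2(5H)-one
Conditions: Ti(OiPr)4 (10 mol%), D-(−)-diisopropyl tartrate (12 mol%), t-BuOOH, 4 Å MS, CH2Cl2, −20 °C
Reagents that add atoms: tert-butyl hydroperoxide, CC(C)(C)OO
Why: Sharpless asymmetric epoxidation touches only the allylic-alcohol olefin, and the D-(−)-tartrate catalyst delivers oxygen to the face that gives C3 (S) and C4 (R), the face opposite to the one L-(+)-tartrate uses to make 2S glycidols.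

Step 8
Reactants: 12 4-{(3E,7E)-10-[(2S,3R)-3-(hydroxymethyl)-3-methyloxiran-2-yl]-4,8-dimethyldeca-3,7-dien-1-yl}furan-2(5H)-one
Product: 15 (3S,4S,8S,9R)-3β,19-dihydroxyhalima-5(10),13-dien-15,16-olide, via silyl triflate 13 (not isolated), via cyclic silylene 14 (not isolated)
Conditions: tBu2Si(OTf)2 (1.05 equiv), 2,6-di-tert-butyl-4-methylpyridine (1.0 equiv), CH2Cl2 (5 mM), −78 → −20 °C; then pyridine, HF·pyridine, THF, 0 °C → rt
Reagents that add atoms: none
Why: Proposed new method: the primary OH is silylated first, so a hindered Si–OTf Lewis acid sits next to the oxirane and binds its oxygen as a five-membered silyloxonium ion; the tertiary C4–O bond then opens with anti attack of the C5=C10 and C8=C9 olefins through a chair–chair array (Stork–Eschenmoser course of a Lewis-acid epoxy-polyene cyclisation; ring A, then ring B), so the (3S,4R)-oxirane fixes 5α-H/10β-CH3 and places the Z-derived CH2O group axial (4β), while the electron-poor butenolide cannot act as a further π-nucleophile; the labd-13-en-8-yl cation, paired only with triflate in a base-free medium, then follows the biogenetic path: H-9α shifts suprafacially to C8 (8β-CH3), CH3-20 moves from C10 to the β face of C9 (9β-CH3, relieving its 1,3-diaxial clash with C19) and H-5 is lost to the tetrasubstituted 5(10)-ene, the TfOH released making olefin formation reversible so that kinetic labdenes funnel to the same product; O3 ends on silicon, which ties O19 into a six-membered silylene and keeps it from capturing C10, and HF·pyridine frees the diol; the closest known reaction types are silyl-triflate- and Lewis-acid-promoted epoxy-polyene cyclisation and the BF3-promoted 1,2-H/1,2-CH3 (friedo) rearrangement of drim-8-enyl and labd-8-enyl cations to 5(10)-enes.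

Step 9
Reactants: 16 3-(4-hydroxyphenyl)propanoic acid
Product: 18 3-[4-(tert-butyldimethylsilyloxy)phenyl]propanoic acid, via bis-silyl derivative 17 (not isolated)
Conditions: t-BuMe2SiCl (2.2 equiv), imidazole, DMF, rt; then K2CO3, THF/H2O, rt; acidify to pH 4
Reagents that add atoms: tert-butyldimethylsilyl chloride, CC(C)(C)[Si](C)(C)Cl
Why: Silylation of both acidic OH groups followed by selective hydrolysis of the labile silyl ester leaves the aryl silyl ether (standard phenol protection).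

Step 10
Reactants: 15 (3S,4S,8S,9R)-3β,19-dihydroxyhalima-5(10),13-dien-15,16-olide; 18 3-[4-(tert-butyldimethylsilyloxy)phenyl]propanoic acid
Product: 19 (3S,4S,8S,9R)-3β-hydroxyhalima-5(10),13-dien-15,16-olid-19-yl 3-[4-(tert-butyldimethylsilyloxy)phenyl]propanoate
Conditions: 18 (1.05 equiv), EDC·HCl, DMAP (0.1 equiv), CH2Cl2, 0 °C
Reagents that add atoms: none
Why: Steglich esterification is selective for the primary C19 hydroxyl over the secondary 3β-hydroxyl, which is hindered by the quaternary C4.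

Step 11
Reactants: 19 (3S,4S,8S,9R)-3β-hydroxyhalima-5(10),13-dien-15,16-olid-19-yl 3-[4-(tert-butyldimethylsilyloxy)phenyl]propanoate
Product: 20 (4S,8S,9R)-3-oxohalima-5(10),13-dien-15,16-olid-19-yl 3-[4-(tert-butyldimethylsilyloxy)phenyl]propanoate
Conditions: Dess–Martin periodinane, CH2Cl2, rt
Reagents that add atoms: none
Why: Dess–Martin oxidation of the only free alcohol gives the ketone; C4 is quaternary, so neither epimerisation nor β-elimination of the acyloxymethyl group is possible.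

Step 12
Reactants: 20 (4S,8S,9R)-3-oxohalima-5(10),13-dien-15,16-olid-19-yl 3-[4-(tert-butyldimethylsilyloxy)phenyl]propanoate
Product: 21 (4S,6S,8S,9R)-6α-hydroxy-3-oxohalima-5(10),13-dien-15,16-olid-19-yl 3-[4-(tert-butyldimethylsilyloxy)phenyl]propanoate
Conditions: SeO2 (0.5 equiv), t-BuOOH (3 equiv), CH2Cl2, rt
Reagents that add atoms: selenium dioxide, O=[Se]=O; tert-butyl hydroperoxide, CC(C)(C)OO
Why: Riley allylic hydroxylation: selenium should add to C10 on the α face (C5 is shielded on both faces by the two C4 substituents and the pseudoaxial 9β-CH3 blocks the β face of C10), the pseudoaxial 6α-H is transferred in the ene step and the [2,3]-shift returns oxygen to C6 on the same face with the olefin back at C5=C10, giving the 6α (6S) alcohol; the C1–H bonds are deactivated by the β-carbonyl.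

Step 13
Reactants: 21 (4S,6S,8S,9R)-6α-hydroxy-3-oxohalima-5(10),13-dien-15,16-olid-19-yl 3-[4-(tert-butyldimethylsilyloxy)phenyl]propanoate
Product: 22 (4S,6S,8S,9R)-6α-hydroxy-3-oxohalima-5(10),13-dien-15,16-olid-19-yl 3-(4-hydroxyphenyl)propanoate (CNP0301014.1)
Conditions: KHF2, MeOH, rt
Reagents that add atoms: none
Why: Fluoride-mediated cleavage of the aryl silyl ether (phenoxide as leaving group) under near-neutral conditions spares both esters, the allylic alcohol and the butenolide.

**Compound list**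
1 | (5E)-6,10-dimethylundeca-5,9-dien-2-one, (E)-geranylacetone | CC(=O)CC/C=C(C)/CCC=C(C)C | starting material
2 | (5E)-1-hydroxy-6,10-dimethylundeca-5,9-dien-2-one | OCC(=O)CC/C=C(C)/CCC=C(C)C | intermediate
3 | 4-[(3E)-4,8-dimethylnona-3,7-dien-1-yl]furan-2(5H)-one | CC(C)=CCC/C(C)=C/CCC1=CC(=O)OC1 | intermediate
4 | 4-[(3E,7E)-9-hydroxy-4,8-dimethylnona-3,7-dien-1-yl]furan-2(5H)-one (not isolated) | OC/C(C)=C/CC/C(C)=C/CCC1=CC(=O)OC1 | intermediate
5 | (2E,6E)-2,6-dimethyl-9-(5-oxo-2,5-dihydrofuran-3-yl)nona-2,6-dienal | O=C/C(C)=C/CC/C(C)=C/CCC1=CC(=O)OC1 | intermediate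
6 | 4-[(3E,7E)-4,8-dimethyldeca-3,7,9-trien-1-yl]furan-2(5H)-one | C=C/C(C)=C/CC/C(C)=C/CCC1=CC(=O)OC1 | intermediate
7 | prop-2-yn-1-ol | C#CCO | starting material
8 | bromomagnesium (2Z)-3-(bromomagnesio)-2-methylprop-2-en-1-olate (not isolated) | Br[Mg]/C=C(C)\CO[Mg]Br | intermediate
9 | (2Z)-3-iodo-2-methylprop-2-en-1-ol | OC/C(C)=C\I | intermediate
10 | 4-[(3E,7E)-10-(9-borabicyclo[3.3.1]nonan-9-yl)-4,8-dimethyldeca-3,7-dien-1-yl]furan-2(5H)-one (not isolated) | B1(CC/C(C)=C/CC/C(C)=C/CCC3=CC(=O)OC3)C2CCCC1CCC2 | intermediate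
11 | 4-[(3E,7E,11Z)-13-hydroxy-4,8,12-trimethyltrideca-3,7,11-trien-1-yl]furan-2(5H)-one | OC/C(C)=C\CC/C(C)=C/CC/C(C)=C/CCC1=CC(=O)OC1 | intermediate
12 | 4-{(3E,7E)-10-[(2S,3R)-3-(hydroxymethyl)-3-methyloxiran-2-yl]-4,8-dimethyldeca-3,7-dien-1-yl}furan-2(5H)-one | OC[C@@]1(C)O[C@H]1CC/C(C)=C/CC/C(C)=C/CCC2=CC(=O)OC2 | intermediate
13 | 12 with its OH converted into O–Si(t-Bu)2–OSO2CF3 (not isolated) | CC(C)(C)[Si](OC[C@@]1(C)O[C@H]1CC/C(C)=C/CC/C(C)=C/CCC2=CC(=O)OC2)(OS(=O)(=O)C(F)(F)F)C(C)(C)C | intermediate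
14 | 3,19-O-(di-tert-butylsilanediyl) derivative of 15, six-membered dioxasilinane across O3 and O19 (not isolated) | C[C@H]1CCC2=C(CC[C@@H]3O[Si](C(C)(C)C)(C(C)(C)C)OC[C@]23C)[C@]1(C)CCC1=CC(=O)OC1 | intermediate
15 | (3S,4S,8S,9R)-3β,19-dihydroxyhalima-5(10),13-dien-15,16-olide; 4-{2-[(1R,2S,5S,6S)-6-hydroxy-5-(hydroxymethyl)-1,2,5-trimethyl-1,2,3,4,5,6,7,8-octahydronaphthalen-1-yl]ethyl}furan-2(5H)-one | C[C@H]1CCC2=C(CC[C@H](O)[C@]2(C)CO)[C@]1(C)CCC1=CC(=O)OC1 | intermediate
16 | 3-(4-hydroxyphenyl)propanoic acid | OC(=O)CCc1ccc(O)cc1 | starting material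
17 | tert-butyldimethylsilyl 3-[4-(tert-butyldimethylsilyloxy)phenyl]propanoate (not isolated) | CC(C)(C)[Si](C)(C)OC(=O)CCc1ccc(O[Si](C)(C)C(C)(C)C)cc1 | intermediate
18 | 3-[4-(tert-butyldimethylsilyloxy)phenyl]propanoic acid | OC(=O)CCc1ccc(O[Si](C)(C)C(C)(C)C)cc1 | intermediate
19 | (3S,4S,8S,9R)-3β-hydroxyhalima-5(10),13-dien-15,16-olid-19-yl 3-[4-(tert-butyldimethylsilyloxy)phenyl]propanoate | C[C@H]1CCC2=C(CC[C@H](O)[C@]2(C)COC(=O)CCc2ccc(O[Si](C)(C)C(C)(C)C)cc2)[C@]1(C)CCC1=CC(=O)OC1 | intermediate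
20 | (4S,8S,9R)-3-oxohalima-5(10),13-dien-15,16-olid-19-yl 3-[4-(tert-butyldimethylsilyloxy)phenyl]propanoate | C[C@H]1CCC2=C(CCC(=O)[C@]2(C)COC(=O)CCc2ccc(O[Si](C)(C)C(C)(C)C)cc2)[C@]1(C)CCC1=CC(=O)OC1 | intermediate
21 | (4S,6S,8S,9R)-6α-hydroxy-3-oxohalima-5(10),13-dien-15,16-olid-19-yl 3-[4-(tert-butyldimethylsilyloxy)phenyl]propanoate | C[C@H]1C[C@H](O)C2=C(CCC(=O)[C@]2(C)COC(=O)CCc2ccc(O[Si](C)(C)C(C)(C)C)cc2)[C@]1(C)CCC1=CC(=O)OC1 | intermediate
22 | (4S,6S,8S,9R)-6α-hydroxy-3-oxohalima-5(10),13-dien-15,16-olid-19-yl 3-(4-hydroxyphenyl)propanoate, CNP0301014.1 | C[C@H]1C[C@H](O)C2=C(CCC(=O)[C@]2(C)COC(=O)CCc2ccc(O)cc2)[C@]1(C)CCC1=CC(=O)OC1 | target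

**Step count**
Total: 13 steps. Longest linear sequence: 11 steps (1–4, 6–8, 10–13); steps 5 and 9 make the two side pieces 9 and 18.

**Three steps most likely to fail**

Step 8 (cascade). The labdenyl cation may simply lose a proton before the hydride and methyl shifts, giving labdene mixtures. The released TfOH may drive the shifts on towards a clerodane, or O19 may capture C10 as a 19,10-ether. A Meinwald shift to a ketone can compete with ring A closure. The fallback sets out from 12 and returns at 15, and separates cyclisation from rearrangement. t-BuPh2SiCl/imidazole (DMF) gives the tert-butyldiphenylsilyl ether of 12 F1. MeAlCl2 (CH2Cl2, −78 °C) then effects only the bicyclisation, to 19-(tert-butyldiphenylsilyloxy)-3β-hydroxylabda-8(17),13-dien-15,16-olide F2; its Δ7 and Δ8 isomers form alongside and are carried on. BF3·OEt2 (CH2Cl2, −40 → 0 °C) brings about the 1,2-H/1,2-CH3 shift to 19-(tert-butyldiphenylsilyloxy)-3β-hydroxyhalima-5(10),13-dien-15,16-olide F3. Bu4NF/AcOH (THF) removes the silyl group to give 15.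

Step 12 (C6 hydroxylation). The selectivity for C6 over C1 rests on a steric argument only, and electronic effects may favour C1. Slow reaction at the tetrasubstituted olefin may also allow α-oxidation of the ketone at C2. The fallback sets out from 20 and returns at 21. CrO3·3,5-dimethylpyrazole (CH2Cl2, −20 °C) oxidises the allylic CH2 by hydrogen-atom abstraction to (4S,8S,9R)-3,6-dioxohalima-5(10),13-dien-15,16-olid-19-yl 3-[4-(tert-butyldimethylsilyloxy)phenyl]propanoate F4, separable from any 1-oxo isomer. Reagent-controlled 1,2-reduction with (R)-Me-CBS oxazaborolidine/catecholborane (toluene, −78 °C) then sets the 6S alcohol; the tetrasubstituted alkenyl carbon is the large group and the hindered C3 ketone reacts more slowly. This gives 21.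

Step 1 (enolate hydroxylation). A hydroxymethyl ketone made from a methyl ketone enolate can be over-oxidised or undergo aldol reaction, and some internal enolate may form. The fallback sets out from 1 and returns at 3, bypassing 2. LiN(iPr)2/Me3SiCl (THF, −78 °C) gives the kinetic silyl enol ether (5E)-6,10-dimethyl-2-(trimethylsilyloxy)undeca-1,5,9-triene F5. N-bromosuccinimide (THF, −78 °C) gives (5E)-1-bromo-6,10-dimethylundeca-5,9-dien-2-one F6. Potassium (diethoxyphosphoryl)acetate (DMF, rt) displaces bromide to give (5E)-6,10-dimethyl-2-oxoundeca-5,9-dien-1-yl (diethoxyphosphoryl)acetate F7. LiCl/DBU (MeCN, rt) closes the butenolide 3 by intramolecular Horner–Wadsworth–Emmons reaction.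

**Further compounds**
F1 | step 8 | 4-{(3E,7E)-10-[(2S,3R)-3-[(tert-butyldiphenylsilyloxy)methyl]-3-methyloxiran-2-yl]-4,8-dimethyldeca-3,7-dien-1-yl}furan-2(5H)-one | CC(C)(C)[Si](OC[C@@]1(C)O[C@H]1CC/C(C)=C/CC/C(C)=C/CCC1=CC(=O)OC1)(c1ccccc1)c1ccccc1
F2 | step 8 | 19-(tert-butyldiphenylsilyloxy)-3β-hydroxylabda-8(17),13-dien-15,16-olide (5α-H, 9α-H, 10β-CH3) | C=C1CC[C@H]2[C@@](C)(CO[Si](c3ccccc3)(c3ccccc3)C(C)(C)C)[C@@H](O)CC[C@]2(C)[C@H]1CCC1=CC(=O)OC1
F3 | step 8 | (3S,4S,8S,9R)-19-(tert-butyldiphenylsilyloxy)-3β-hydroxyhalima-5(10),13-dien-15,16-olide | C[C@H]1CCC2=C(CC[C@H](O)[C@]2(C)CO[Si](c2ccccc2)(c2ccccc2)C(C)(C)C)[C@]1(C)CCC1=CC(=O)OC1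
F4 | step 12 | (4S,8S,9R)-3,6-dioxohalima-5(10),13-dien-15,16-olid-19-yl 3-[4-(tert-butyldimethylsilyloxy)phenyl]propanoate | C[C@H]1CC(=O)C2=C(CCC(=O)[C@]2(C)COC(=O)CCc2ccc(O[Si](C)(C)C(C)(C)C)cc2)[C@]1(C)CCC1=CC(=O)OC1
F5 | step 1 | (5E)-6,10-dimethyl-2-(trimethylsilyloxy)undeca-1,5,9-triene | C=C(O[Si](C)(C)C)CC/C=C(C)/CCC=C(C)C
F6 | step 1 | (5E)-1-bromo-6,10-dimethylundeca-5,9-dien-2-one | BrCC(=O)CC/C=C(C)/CCC=C(C)C
F7 | step 1 | (5E)-6,10-dimethyl-2-oxoundeca-5,9-dien-1-yl (diethoxyphosphoryl)acetate | CCOP(=O)(OCC)CC(=O)OCC(=O)CC/C=C(C)/CCC=C(C)C
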